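**Plan** (quinone ring numbered C1(=O), C2(OMe), C3(OMe), C4(=O), C5(CH2-imidazole), C6(H))
- Retrosynthesis cuts, in order: the quinone C5=C6 bond (giving acyclic Z-enedione 15); reconnection of C1 to C4 as a squarate-derived cyclobutene-1,2-diol; the CH2–C5(imidazole) bond; the hydantoin C=N bond; the imidazole ring (N-propargylguanidine); the aryl–alkyne bond.
- Forward: aminoimidazole ring, then dehydrohydantoin, then C5 iodide; separately dimethyl squarate takes up methyl (future C6) and vinyl (future C5 plus the CH2 link); B-alkyl Suzuki union; glycol cleavage opens the four-membered ring; the quinone ring is closed last.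
- Enabling feature: C5 and C6 are the two α-carbons of the 1,4-diketone C4(=O)/C1(=O), so C5–C6 is the central bond of a 1,4-dicarbonyl and can be made by oxidative union of two enol carbons of like polarity; the C2=C3 bis-methoxy alkene holds them cis and aromatisation to the hydroquinone drives the closure.
- Stereochemistry: the target is achiral; the diol stereocentres (12–14) and C5 of 17 are transient; the only geometry that matters, Z at C2=C3, is inherited from the four-membered ring.

Key step: step 8

Remark: diols 12–14 are formed and used as racemic cis/trans mixtures, so their SMILES carry no configuration; both carbinol centres are destroyed in step 7.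

**Step 1**
Reactants: 1 4-iodoanisole; 2 N-methylpropargylamine
Product: 3 3-(4-methoxyphenyl)-N-methylprop-2-yn-1-amine
Conditions: Pd(PPh3)2Cl2 (2 mol %), CuI (4 mol %), Et3N, THF, rt
Reagents that add atoms: none
Why: Sonogashira coupling of an aryl iodide with a terminal alkyne runs at room temperature and tolerates the free secondary amine.

**Step 2**
Reactants: 3 3-(4-methoxyphenyl)-N-methylprop-2-yn-1-amine
Product: 6 4-(4-methoxybenzyl)-1-methyl-1H-imidazol-2-amine, via N-propargylguanidine 4 (not isolated), via benzylidene imidazoline 5 (not isolated)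
Conditions: HCl (1 equiv), H2NCN, EtOH, 80 °C; then Et3N, AgNO3 (10 mol %), MeCN, 50 °C
Reagents that add atoms: cyanamide, NC#N
Why: Guanylation of the amine hydrochloride with cyanamide, then AgNO3-catalysed 5-exo-dig hydroamination of the N-propargylguanidine and prototropic aromatisation, should place N-methyl next to the unsubstituted ring carbon C5 and the 4-methoxybenzyl group on C4.

**Step 3**
Reactants: 6 4-(4-methoxybenzyl)-1-methyl-1H-imidazol-2-amine; 7 1-methylparabanic acid
Product: 8 C5-unsubstituted dehydrohydantoin (N2-(1-methyl-2,5-dioxoimidazol-4-yl) derivative of 6)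
Conditions: BSA [N,O-bis(trimethylsilyl)acetamide], MeCN, 80 °C; then 6, PhMe, 110 °C
Reagents that add atoms: none
Why: Silylation-mediated condensation of a 2-aminoimidazole with 1-methylparabanic acid is the standard dehydrohydantoin installation of the naamidine family; O-silylation of the N–H lactam activates C4 of the trione, which fixes the regiochemistry.

**Step 4**
Reactants: 8 C5-unsubstituted dehydrohydantoin
Product: 9 5-iodoimidazole dehydrohydantoin
Conditions: NIS, MeCN, 0 °C, dark
Reagents that add atoms: N-iodosuccinimide, O=C1CCC(=O)N1I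
Why: Electrophilic aromatic iodination should occur at C5, the only free and most electron-rich ring position, while the para-substituted anisole ring is inert to NIS without acid.

**Step 5**
Reactants: 10 dimethyl squarate
Product: 12 3,4-dimethoxy-1-methyl-2-vinylcyclobut-3-ene-1,2-diol, via lithium cyclobutenone alkoxide 11 (not isolated)
Conditions: MeLi (1.0 equiv), THF, −78 °C; CH2=CHMgBr (1.3 equiv), −78 °C; aq. NH4Cl at −78 °C
Reagents that add atoms: methyllithium, [Li]C; vinylmagnesium bromide, C=C[Mg]Br
Why: Two successive 1,2-carbonyl additions to a squarate ester (alkyllithium, then Grignard addition to the vinylogous-ester carbonyl of the alkoxide) with a cold quench should give the diol before the dialkoxide can ring-open; the two new stereocentres are not controlled and need not be.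

**Step 6**
Reactants: 12 3,4-dimethoxy-1-methyl-2-vinylcyclobut-3-ene-1,2-diol; 9 5-iodoimidazole dehydrohydantoin
Product: 14 coupled cyclobutenediol (5-[2-(cyclobutenediol)ethyl]imidazole), via B-alkyl-9-BBN 13 (not isolated)
Conditions: 9-BBN (3 equiv), THF, 0 °C to rt; then aq. Cs2CO3 (destroys excess B–H), 9, Pd(dppf)Cl2 (10 mol %), AsPh3, DMF, rt
Reagents that add atoms: none
Why: B-alkyl Suzuki–Miyaura coupling: 9-BBN hydroborates only the monosubstituted alkene (anti-Markovnikov; the tetrasubstituted enol-ether alkene is inert) and the primary alkylborane should couple with the heteroaryl iodide at room temperature under mild carbonate conditions.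

**Step 7**
Reactants: 14 coupled cyclobutenediol
Product: 15 (Z)-4,5-dimethoxy-3,6-dioxohept-4-enyl imidazole (seco-quinone)
Conditions: Pb(OAc)4 (1.1 equiv), pyridine, CH2Cl2, −20 to 0 °C
Reagents that add atoms: none
Why: Criegee glycol cleavage of the strained ditertiary 1,2-diol breaks the ring C–C bond, so the two ketones emerge cis on the C(OMe)=C(OMe) bond and the Z geometry is set by the former ring.

**Step 8**
Reactants: 15 (Z)-enedione (seco-quinone)
Product: 19 naamidine F, via bis(enol silane) 16 (not isolated), via cyclohexenedione 17 (not isolated), via hydroquinone 18 (not isolated)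
Conditions: TMSOTf (3.5 equiv), Et3N, CH2Cl2, 0 °C; filter under Ar, concentrate; Ag2O (3 equiv), DMSO, rt to 60 °C
Reagents that add atoms: none
Why: Proposed new method: TMSOTf/Et3N enolises both vinylogous-ester ketones of 15 (each has a single enolisable side, as in the preparation of the Danishefsky diene) to triene 16; Ag2O then turns one enol silane into a silver enolate/α-keto radical that adds to the carbon terminus of the other enol silane, a second electron transfer with loss of the silyl groups gives ene-dione 17, and 17 tautomerises to hydroquinone 18, which further Ag2O oxidises to the quinone. The closest known reaction type is the Ag2O-mediated oxidative coupling of ketone enol silanes to 1,4-diketones and its intramolecular relatives with other one-electron oxidants; new is that both carbonyl carbons lie inside the ring being closed, so that the coupling product aromatises. The six-membered ring closes by 6-endo-trig radical addition joining the two termini of a (Z)-hexa-1,3,5-triene (a thermal 6π disrotatory closure of 16 would give the same skeleton after oxidation). The one new stereocentre, C5 of 17, is not controlled and is erased on aromatisation. The step needs C5–C6 closure in preference to five-ring or C–O closure, and oxidation of the enol silanes in preference to the heteroarene: the Z C2=C3 bond inherited from the four-membered ring holds the two enol termini within bonding distance, radical attack at the unsubstituted CH2 terminus gives the stabilised α-silyloxy radical, and the tetra-oxygenated triene should be the most easily oxidised part of the molecule.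

**Compound list**
1 | 4-iodoanisole | COc1ccc(I)cc1 | starting material
2 | N-methylpropargylamine | CNCC#C | starting material
3 | 3-(4-methoxyphenyl)-N-methylprop-2-yn-1-amine | CNCC#Cc1ccc(OC)cc1 | intermediate
4 | 1-[3-(4-methoxyphenyl)prop-2-yn-1-yl]-1-methylguanidine | CN(CC#Cc1ccc(OC)cc1)C(N)=N | intermediate
5 | (Z)-4-(4-methoxybenzylidene)-1-methyl-4,5-dihydro-1H-imidazol-2-amine | CN1C/C(=C/c2ccc(OC)cc2)N=C1N | intermediate
6 | 4-(4-methoxybenzyl)-1-methyl-1H-imidazol-2-amine | Cn1cc(Cc2ccc(OC)cc2)nc1N | intermediate
7 | 1-methylimidazolidine-2,4,5-trione (1-methylparabanic acid) | CN1C(=O)NC(=O)C1=O | starting material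
8 | 4-{[4-(4-methoxybenzyl)-1-methyl-1H-imidazol-2-yl]amino}-1-methyl-1H-imidazole-2,5-dione | Cn1cc(Cc2ccc(OC)cc2)nc1NC1=NC(=O)N(C)C1=O | intermediate
9 | 4-{[5-iodo-4-(4-methoxybenzyl)-1-methyl-1H-imidazol-2-yl]amino}-1-methyl-1H-imidazole-2,5-dione | Cn1c(I)c(Cc2ccc(OC)cc2)nc1NC1=NC(=O)N(C)C1=O | intermediate
10 | dimethyl squarate (3,4-dimethoxycyclobut-3-ene-1,2-dione) | COC1=C(OC)C(=O)C1=O | starting material
11 | lithium 2,3-dimethoxy-1-methyl-4-oxocyclobut-2-en-1-olate | [Li+].COC1=C(OC)C(C)([O-])C1=O | intermediate
12 | 3,4-dimethoxy-1-methyl-2-vinylcyclobut-3-ene-1,2-diol (racemic, cis/trans mixture) | COC1=C(OC)C(O)(C=C)C1(C)O | intermediate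
13 | 2-[2-(9-borabicyclo[3.3.1]nonan-9-yl)ethyl]-3,4-dimethoxy-1-methylcyclobut-3-ene-1,2-diol (racemic, cis/trans mixture) | COC1=C(OC)C(O)(CCB2C3CCCC2CCC3)C1(C)O | intermediate
14 | 4-({5-[2-(1,2-dihydroxy-3,4-dimethoxy-2-methylcyclobut-3-en-1-yl)ethyl]-4-(4-methoxybenzyl)-1-methyl-1H-imidazol-2-yl}amino)-1-methyl-1H-imidazole-2,5-dione (racemic, cis/trans mixture) | COC1=C(OC)C(O)(CCc2c(Cc3ccc(OC)cc3)nc(NC3=NC(=O)N(C)C3=O)n2C)C1(C)O | intermediate
15 | 4-({5-[(4Z)-4,5-dimethoxy-3,6-dioxohept-4-en-1-yl]-4-(4-methoxybenzyl)-1-methyl-1H-imidazol-2-yl}amino)-1-methyl-1H-imidazole-2,5-dione | CC(=O)/C(OC)=C(OC)\C(=O)CCc1c(Cc2ccc(OC)cc2)nc(NC2=NC(=O)N(C)C2=O)n1C | intermediate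
16 | 4-({5-[(2Z,4Z)-4,5-dimethoxy-3,6-bis(trimethylsilyloxy)hepta-2,4,6-trien-1-yl]-4-(4-methoxybenzyl)-1-methyl-1H-imidazol-2-yl}amino)-1-methyl-1H-imidazole-2,5-dione (amidine N–H drawn unsilylated) | C=C(O[Si](C)(C)C)/C(OC)=C(OC)\C(O[Si](C)(C)C)=C\Cc1c(Cc2ccc(OC)cc2)nc(NC2=NC(=O)N(C)C2=O)n1C | intermediate
17 | 4-({5-[(4,5-dimethoxy-3,6-dioxocyclohex-4-en-1-yl)methyl]-4-(4-methoxybenzyl)-1-methyl-1H-imidazol-2-yl}amino)-1-methyl-1H-imidazole-2,5-dione (racemic) | COC1=C(OC)C(=O)C(Cc2c(Cc3ccc(OC)cc3)nc(NC3=NC(=O)N(C)C3=O)n2C)CC1=O | intermediate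
18 | 4-({5-[(2,5-dihydroxy-3,4-dimethoxyphenyl)methyl]-4-(4-methoxybenzyl)-1-methyl-1H-imidazol-2-yl}amino)-1-methyl-1H-imidazole-2,5-dione | COc1c(OC)c(O)c(Cc2c(Cc3ccc(OC)cc3)nc(NC3=NC(=O)N(C)C3=O)n2C)cc1O | intermediate
19 | naamidine F | COC1=C(OC)C(=O)C(Cc2c(Cc3ccc(OC)cc3)nc(NC3=NC(=O)N(C)C3=O)n2C)=CC1=O | target

**Totals**
Total steps: 8. Longest linear sequence: 7 (steps 1, 2, 3, 4, 6, 7, 8); step 5 is the convergent branch.

**Steps most likely to fail**

1. Step 8 (proposed new method). Possible failure processes: aldol-type closure of the mono-enol silane onto the second, silyl-activated ketone to a five-membered ring before the second enolisation; one-electron oxidation of the acylaminoimidazole competing with that of the enol silanes; hydrolysis of the triene before it is oxidised. Fallback with known chemistry, which separates ring closure from oxidation: 15 is converted with TBSOTf/Et3N at −78 °C into the isolable bis(tert-butyldimethylsilyl enol ether) F1. Heating F1 in toluene at about 100 °C should close the same C5–C6 bond by thermal disrotatory 6π electrocyclisation of the (Z)-hexatriene, giving the 1,4-bis(silyloxy)cyclohexa-1,3-diene F2. DDQ dehydrogenation at 0 °C should give the hydroquinone bis(silyl ether) F3, and AcOH-buffered TBAF releases hydroquinone 18. The route is rejoined at 18, which Ag2O in ether oxidises to 19.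

2. Step 6. Possible failure processes: protodeiodination of the electron-rich iodide and slow transmetalation of the hydroxyl-chelated alkylborane; base-promoted electrocyclic opening of the cyclobutenediol; hydrolytic opening of the acylamidine ring in aqueous carbonate. Fallback, an sp–sp2 coupling followed by saturation: 10 is treated with MeLi and then HC≡CMgBr as in step 5 to give the ethynyl diol F4. Sonogashira coupling of F4 with 9 (Pd(PPh3)2Cl2, CuI, Et3N, THF, rt) gives the alkyne-linked diol F5, and hydrogenation (H2, 1 atm, Pd/C, EtOAc) saturates the alkyne. The route is rejoined at 14.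

3. Step 5. Possible failure processes: oxyanion-accelerated conrotatory opening of the four-membered ring at the dialkoxide stage; conjugate addition–elimination of the Grignard reagent at a methoxy-bearing carbon. Fallback, in which no dialkoxide is ever formed: 10 and MeLi give, after a cold quench, isolated 4-hydroxy-2,3-dimethoxy-4-methylcyclobut-2-en-1-one F6. TESCl/imidazole caps it as the triethylsilyl ether F7. CH2=CHMgBr with CeCl3 at −78 °C adds to the remaining carbonyl of the neutral ether to give the mono-silylated diol F8, and AcOH-buffered TBAF removes the silyl group. The route is rejoined at 12.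

**Further compounds**
F1 | step 8 | bis(tert-butyldimethylsilyl enol ether) of 15 | C=C(O[Si](C)(C)C(C)(C)C)/C(OC)=C(OC)\C(O[Si](C)(C)C(C)(C)C)=C\Cc1c(Cc2ccc(OC)cc2)nc(NC2=NC(=O)N(C)C2=O)n1C
F2 | step 8 | 1,4-bis(tert-butyldimethylsilyloxy)-2,3-dimethoxy-5-(imidazolylmethyl)cyclohexa-1,3-diene (racemic) | COC1=C(O[Si](C)(C)C(C)(C)C)CC(Cc2c(Cc3ccc(OC)cc3)nc(NC3=NC(=O)N(C)C3=O)n2C)C(O[Si](C)(C)C(C)(C)C)=C1OC
F3 | step 8 | bis(tert-butyldimethylsilyl) ether of hydroquinone 18 | COc1c(OC)c(O[Si](C)(C)C(C)(C)C)c(Cc2c(Cc3ccc(OC)cc3)nc(NC3=NC(=O)N(C)C3=O)n2C)cc1O[Si](C)(C)C(C)(C)C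
F4 | step 6 | 2-ethynyl-3,4-dimethoxy-1-methylcyclobut-3-ene-1,2-diol (racemic, cis/trans mixture) | COC1=C(OC)C(O)(C#C)C1(C)O
F5 | step 6 | alkyne-linked cyclobutenediol (5-alkynylimidazole dehydrohydantoin) | COC1=C(OC)C(O)(C#Cc2c(Cc3ccc(OC)cc3)nc(NC3=NC(=O)N(C)C3=O)n2C)C1(C)O
F6 | step 5 | 4-hydroxy-2,3-dimethoxy-4-methylcyclobut-2-en-1-one (racemic) | COC1=C(OC)C(C)(O)C1=O
F7 | step 5 | 2,3-dimethoxy-4-methyl-4-(triethylsilyloxy)cyclobut-2-en-1-one (racemic) | COC1=C(OC)C(C)(O[Si](CC)(CC)CC)C1=O
F8 | step 5 | 2,3-dimethoxy-4-methyl-4-(triethylsilyloxy)-1-vinylcyclobut-2-en-1-ol (racemic, cis/trans mixture) | COC1=C(OC)C(O)(C=C)C1(C)O[Si](CC)(CC)CC
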